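**Retrosynthetic overview**

1. Numbering (caryophyllane): C1/C9 are the cyclobutane ring-fusion carbons, C4 the O-bearing quaternary carbon, C5 the adjacent CH, C8 the methylidene carbon, C1′ the benzylic CH.
2. The dihydropyran is formed last: O–C4 and C1′–C5 by hetero-Diels–Alder addition of the ortho-quinone methide (benzaldehyde + 2,4-diformylphloroglucinol) to (+)-β-caryophyllene.
3. Enabling feature: at the C4–C5 bond shared by the nine-membered carbocycle and the dihydropyran, O and C1′ are syn while the ring bonds C4–C3 and C5–C6 are anti (methyl cis to C6). This is the imprint of a suprafacial addition to an (E)-trisubstituted ring olefin, so C4–C5 is made as C4=C5 by ring-closing metathesis, which closes the nine-membered ring (Z); the olefin is then inverted to E.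
4. The metathesis precursor, a trans-cyclobutane with an isopropenyl arm and a pentenoyl arm, comes from an enantioselective cyclohexenone–isobutene [2+2] photoadduct. Its six-membered ring is a temporary ring, cut between the carbons that become C8 and C4.
5. Ring order: cyclobutane → nine-membered carbocycle → dihydropyran.

Key step: step 8

Remark: in this numbering the target is (1S,9R) at the cyclobutane, the mirror image of commercial (−)-β-caryophyllene, so the terpenoid half is built de novo.
Remark: the oxazaborolidine is written in its (S)-prolinol-derived form; if its sense of induction is opposite to that needed for the (6S) photoadduct, the (R)-enantiomer is used and nothing else changes.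

**Route**

Step 1
Reactants: 1 cyclohex-2-en-1-one; 2 2-methylpropene (isobutene)
Product: 4 (1S,6S)-7,7-dimethylbicyclo[4.2.0]octan-2-one (cis-fused), via trans-fused photoadduct 3 (not isolated)
Conditions: 2 (excess), AlBr3 complex of (S)-3,3-bis(3,5-dimethylphenyl)-1-(2,4,6-trifluorophenyl)tetrahydro-1H,3H-pyrrolo[1,2-c][1,3,2]oxazaborole (50 mol%), CH2Cl2, hν (366 nm), −75 °C; then basic Al2O3, CH2Cl2, rt
Reagents that add atoms: none
Why: Lewis-acid-catalysed enantioselective enone–alkene [2+2] photocycloaddition: the catalyst binds the enone carbonyl and shields one face, head-to-tail addition places CMe2 next to the β-carbon and fixes that stereocentre (C6, S), and basic alumina equilibrates the α-carbon of the strained trans-fused adduct to the cis-fused ketone.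

Step 2
Reactants: 4 (1S,6S)-7,7-dimethylbicyclo[4.2.0]octan-2-one
Product: 5 trimethyl{[(1S,6S)-7,7-dimethylbicyclo[4.2.0]oct-2-en-2-yl]oxy}silane
Conditions: LiN(iPr)2, THF, −78 °C; Me3SiCl, −78 °C → rt
Reagents that add atoms: chlorotrimethylsilane, C[Si](C)(C)Cl
Why: Kinetic deprotonation by the hindered amide occurs at the α′-CH2 rather than at the ring-fusion methine, and O-silylation traps that enolate regioselectively (silyl enol ether formation) without touching either stereocentre.

Step 3
Reactants: 5 trimethyl{[(1S,6S)-7,7-dimethylbicyclo[4.2.0]oct-2-en-2-yl]oxy}silane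
Product: 6 (1S,2S)-3,3-dimethyl-2-(3-oxopropyl)cyclobutane-1-carboxylic acid (cis)
Conditions: O3, CH2Cl2, −78 °C; Me2S, −78 °C → rt; H2O
Reagents that add atoms: ozone, [O-][O+]=O
Why: Ozonolysis of the silyl enol ether cuts the temporary six-membered ring between the future C8 and C4 to a silyl ester and an aldehyde, and reductive work-up with hydrolysis should give the aldehyde acid with the cyclobutane stereocentres intact.

Step 4
Reactants: 6 (1S,2S)-3,3-dimethyl-2-(3-oxopropyl)cyclobutane-1-carboxylic acid
Product: 7 (1S,2S)-2-(3-hydroxybutyl)-3,3-dimethylcyclobutane-1-carboxylic acid (both carbinol epimers)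
Conditions: MeMgBr (3 equiv), THF, −78 → 0 °C; aq. NH4Cl, then pH 3
Reagents that add atoms: methylmagnesium bromide, C[Mg]Br
Why: Grignard addition to the aldehyde after in situ formation of the unreactive magnesium carboxylate; the new carbinol centre forms without control and is removed in the next step.

Step 5
Reactants: 7 (1S,2S)-2-(3-hydroxybutyl)-3,3-dimethylcyclobutane-1-carboxylic acid
Product: 8 (1S,2S)-3,3-dimethyl-2-(3-oxobutyl)cyclobutane-1-carboxylic acid
Conditions: Dess–Martin periodinane, CH2Cl2, rt
Reagents that add atoms: none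
Why: Dess–Martin oxidation of the secondary alcohol to the methyl ketone tolerates the free acid and does not epimerise the cyclobutane.

Step 6
Reactants: 8 (1S,2S)-3,3-dimethyl-2-(3-oxobutyl)cyclobutane-1-carboxylic acid
Product: 9 (1S,2S)-3,3-dimethyl-2-(3-methylbut-3-en-1-yl)cyclobutane-1-carboxylic acid
Conditions: Ph3PCH3Br, KOtBu (3 equiv each), THF, 0 °C → rt; aq. HCl work-up
Reagents that add atoms: methyltriphenylphosphonium bromide, C[P+](c1ccccc1)(c1ccccc1)c1ccccc1.[Br-]
Why: Wittig methylenation of the methyl ketone installs the isopropenyl arm (future C4 with its methyl), the carboxylate formed by the first equivalent of base being inert to the ylide.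

Step 7
Reactants: 9 (1S,2S)-3,3-dimethyl-2-(3-methylbut-3-en-1-yl)cyclobutane-1-carboxylic acid
Product: 11 1-[(1R,2S)-3,3-dimethyl-2-(3-methylbut-3-en-1-yl)cyclobutyl]pent-4-en-1-one (trans), via cis ketone 10 (not isolated)
Conditions: but-3-enyllithium (3.5 equiv; from 4-bromobut-1-ene and Li, Et2O), Et2O, 0 °C → rt; aq. NH4Cl; then NaOMe (cat.), MeOH, rt
Reagents that add atoms: but-3-enyllithium, [Li]CCC=C
Why: Addition of the organolithium to the lithium carboxylate gives a stable gem-diolate that releases the ketone only on work-up (ketone synthesis from a carboxylic acid), and methoxide then epimerises the now enolisable C9 to the thermodynamically favoured trans-1,2-disubstituted cyclobutane.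

Step 8
Reactants: 11 1-[(1R,2S)-3,3-dimethyl-2-(3-methylbut-3-en-1-yl)cyclobutyl]pent-4-en-1-one
Product: 12 (1S,4Z,9R)-4,11,11-trimethylbicyclo[7.2.0]undec-4-en-8-one
Conditions: second-generation Hoveyda–Grubbs catalyst RuCl2(=CH-C6H4-2-OiPr)(H2IMes) (10 mol%), toluene (1 mM), 80 °C, argon sparge
Reagents that add atoms: none
Why: The Ru alkylidene loads on the monosubstituted C5=CH2 terminus, engages the 1,1-disubstituted C4=CH2 group by [2+2]/retro-[2+2] and expels ethene, so the new C4=C5 bond closes the nine-membered carbocycle (ring-closing olefin metathesis). The closest known reaction type is ring-closing metathesis to eight- and nine-membered carbocycles and oxacycles, which delivers Z-olefins. The ring closes between two sp2 termini as an endocyclic olefin; the trans-1,2 arms on the rigid cyclobutane and the sp2 C8 carbonyl remove rotors and hold the chain ends within reach. No stereocentre is created: the olefin should be Z because the metallacycle leading to an (E)-cyclononene is far more strained and the reaction is reversible enough to settle on the less strained isomer, while C9 is already in its stable trans arrangement. The selectivity needed is ring closure over oligomerisation and over any other metathesis mode; high dilution with ethene removal secures the first, and keeping C8 as a ketone (no exocyclic methylene yet) leaves only the two olefins that must react.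

Step 9
Reactants: 12 (1S,4Z,9R)-4,11,11-trimethylbicyclo[7.2.0]undec-4-en-8-one
Product: 13 (1S,4Z,9R)-4,11,11-trimethyl-8-methylidenebicyclo[7.2.0]undec-4-ene (antipode of isocaryophyllene)
Conditions: Ph3PCH3Br, KOtBu, toluene, 60 °C
Reagents that add atoms: methyltriphenylphosphonium bromide, C[P+](c1ccccc1)(c1ccccc1)c1ccccc1.[Br-]
Why: Wittig methylenation of the cyclononenone installs the C8 methylidene; C9 already has its stable trans configuration, so the basic ylide cannot erode it.

Step 10
Reactants: 13 (1S,4Z,9R)-4,11,11-trimethyl-8-methylidenebicyclo[7.2.0]undec-4-ene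
Product: 14 (1S,4S,6R,10R)-4,12,12-trimethyl-9-methylidene-5-oxatricyclo[8.2.0.0(4,6)]dodecane (cis-epoxide; one of the two face isomers is drawn)
Conditions: mCPBA (1.05 equiv), NaHCO3, CH2Cl2, 0 °C
Reagents that add atoms: 3-chloroperbenzoic acid, OOC(=O)c1cccc(Cl)c1
Why: Prilezhaev epoxidation is faster at the electron-richer trisubstituted ring olefin than at the 1,1-disubstituted exocyclic one and is stereospecifically syn; the face attacked does not matter because both cis-epoxides converge in the next step.

Step 11
Reactants: 14 (1S,4S,6R,10R)-4,12,12-trimethyl-9-methylidene-5-oxatricyclo[8.2.0.0(4,6)]dodecane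
Product: 17 (1S,4E,9R)-4,11,11-trimethyl-8-methylidenebicyclo[7.2.0]undec-4-ene [(+)-β-caryophyllene], via lithium alkoxyphosphine 15 (not isolated), via phosphonium betaine 16 (not isolated)
Conditions: LiPPh2, THF, rt; then MeI, rt → 40 °C
Reagents that add atoms: none
Why: Stereospecific olefin inversion: the phosphide opens the epoxide by SN2 at the secondary C5 with inversion, P-methylation gives the betaine, and its syn-elimination through an oxaphosphetane (Wittig-type collapse) should give the (E)-olefin, as in the known cis-to-trans inversion of cyclooctene.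

Step 12
Reactants: 17 (+)-β-caryophyllene; 18 benzaldehyde; 19 2,4,6-trihydroxybenzene-1,3-dicarbaldehyde (2,4-diformylphloroglucinol)
Product: 21 psidial A (enantiomer as specified; 1S,4S,5R,9R,1′R in caryophyllane numbering), via ortho-quinone methide 20 (not isolated)
Conditions: 17 (excess), H2O, PTS surfactant (5% w/v), 100 °C, sealed tube
Reagents that add atoms: none
Why: Knoevenagel condensation at the free ring position of 19 gives the ortho-quinone methide, which adds to the strained (E)-olefin in an inverse-electron-demand hetero-Diels–Alder reaction: O bonds to the tertiary C4 and C1′ to C5, suprafacial addition gives the trans ring fusion with the methyl cis to C6, attack on the exposed olefin face (the face peracids choose in caryophyllene) sets C4 and C5 relative to C1/C9, and the phenyl orientation sets C1′ (target: phenyl cis to the C4-methyl), the C1′ epimer being the expected co-product to be removed by chromatography.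

**Compound list**

1 | cyclohex-2-en-1-one | O=C1C=CCCC1 | starting material
2 | 2-methylpropene (isobutene) | C=C(C)C | starting material
3 | (1R,6S)-7,7-dimethylbicyclo[4.2.0]octan-2-one (trans-fused photoadduct) | O=C1CCC[C@H]2[C@H]1CC2(C)C | intermediate
4 | (1S,6S)-7,7-dimethylbicyclo[4.2.0]octan-2-one (cis-fused) | O=C1CCC[C@H]2[C@@H]1CC2(C)C | intermediate
5 | trimethyl{[(1S,6S)-7,7-dimethylbicyclo[4.2.0]oct-2-en-2-yl]oxy}silane | C[Si](C)(C)OC1=CCC[C@H]2[C@@H]1CC2(C)C | intermediate
6 | (1S,2S)-3,3-dimethyl-2-(3-oxopropyl)cyclobutane-1-carboxylic acid | O=CCC[C@H]1[C@@H](C(=O)O)CC1(C)C | intermediate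
7 | (1S,2S)-2-(3-hydroxybutyl)-3,3-dimethylcyclobutane-1-carboxylic acid (both carbinol epimers) | CC(O)CC[C@H]1[C@@H](C(=O)O)CC1(C)C | intermediate
8 | (1S,2S)-3,3-dimethyl-2-(3-oxobutyl)cyclobutane-1-carboxylic acid | CC(=O)CC[C@H]1[C@@H](C(=O)O)CC1(C)C | intermediate
9 | (1S,2S)-3,3-dimethyl-2-(3-methylbut-3-en-1-yl)cyclobutane-1-carboxylic acid | C=C(C)CC[C@H]1[C@@H](C(=O)O)CC1(C)C | intermediate
10 | 1-[(1S,2S)-3,3-dimethyl-2-(3-methylbut-3-en-1-yl)cyclobutyl]pent-4-en-1-one (cis) | C=C(C)CC[C@H]1[C@@H](C(=O)CCC=C)CC1(C)C | intermediate
11 | 1-[(1R,2S)-3,3-dimethyl-2-(3-methylbut-3-en-1-yl)cyclobutyl]pent-4-en-1-one (trans) | C=C(C)CC[C@H]1[C@H](C(=O)CCC=C)CC1(C)C | intermediate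
12 | (1S,4Z,9R)-4,11,11-trimethylbicyclo[7.2.0]undec-4-en-8-one | C/C1=C/CCC(=O)[C@@H]2CC(C)(C)[C@H]2CC1 | intermediate
13 | (1S,4Z,9R)-4,11,11-trimethyl-8-methylidenebicyclo[7.2.0]undec-4-ene | C/C1=C/CCC(=C)[C@@H]2CC(C)(C)[C@H]2CC1 | intermediate
14 | (1S,4S,6R,10R)-4,12,12-trimethyl-9-methylidene-5-oxatricyclo[8.2.0.0(4,6)]dodecane | C[C@]12CC[C@H]3[C@@H](CC3(C)C)C(=C)CC[C@H]1O2 | intermediate
15 | lithium (1S,4S,5S,9R)-5-(diphenylphosphanyl)-4,11,11-trimethyl-8-methylidenebicyclo[7.2.0]undecan-4-olate | C[C@]1([O-])CC[C@H]2[C@@H](CC2(C)C)C(=C)CC[C@@H]1P(c1ccccc1)c1ccccc1.[Li+] | intermediate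
16 | (1S,4S,5S,9R)-4,11,11-trimethyl-8-methylidene-5-[methyl(diphenyl)phosphaniumyl]bicyclo[7.2.0]undecan-4-olate (betaine) | C[C@]1([O-])CC[C@H]2[C@@H](CC2(C)C)C(=C)CC[C@@H]1[P+](C)(c1ccccc1)c1ccccc1 | intermediate
17 | (1S,4E,9R)-4,11,11-trimethyl-8-methylidenebicyclo[7.2.0]undec-4-ene, (+)-β-caryophyllene | C/C1=C\CCC(=C)[C@@H]2CC(C)(C)[C@H]2CC1 | intermediate
18 | benzaldehyde | O=Cc1ccccc1 | starting material
19 | 2,4,6-trihydroxybenzene-1,3-dicarbaldehyde | O=Cc1c(O)cc(O)c(C=O)c1O | starting material
20 | 5-benzylidene-2,4-dihydroxy-6-oxocyclohexa-1,3-diene-1,3-dicarbaldehyde (ortho-quinone methide) | O=CC1=C(O)C(C=O)=C(O)C(=Cc2ccccc2)C1=O | intermediate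
21 | psidial A, enantiomer as specified | C=C1CC[C@@H]2[C@H](c3ccccc3)c3c(O)c(C=O)c(O)c(C=O)c3O[C@@]2(C)CC[C@H]2[C@H]1CC2(C)C | target

**Step count**

Total steps: 12. Longest linear sequence: 12 steps (from cyclohex-2-en-1-one; 18 and 19 enter in the last step).

**Steps most likely to fail**

Step 8. Closure of the strained nine-membered ring may lose to intermolecular metathesis (dimers, oligomers) or be slowed by carbonyl chelation of the alkylidene. The same C4=C5 bond would then be closed by reductive carbonyl coupling. The fallback sets out from 7. Amide coupling (MeNHOMe·HCl, EDC·HCl, iPr2NEt, CH2Cl2) should give Weinreb amide F1. [2-(1,3-Dioxolan-2-yl)ethyl]magnesium bromide (THF, 0 °C) and then NaOMe/MeOH should give trans hydroxy ketone F2. Wittig methylenation (Ph3PCH3Br, KOtBu) should give methylidene alcohol F3, and Dess–Martin oxidation should give methyl ketone F4. Aqueous HCl in THF should free keto aldehyde F5. McMurry coupling (TiCl3(DME)1.5, Zn–Cu couple, DME, reflux, slow addition) should then close the ring and come back to the route at 13; any E isomer formed is 17 itself.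

Step 12. In hot water the quinone methide may be lost to hydration and self-condensation, and the two phenyl orientations may be poorly discriminated at C1′. The quinone methide 20 would then be generated by oxidation instead of condensation. The fallback sets out from 18 and 19. Reductive benzylation (Hantzsch ester, L-proline, CH2Cl2/EtOH, rt) should give 5-benzyl-2,4,6-trihydroxybenzene-1,3-dicarbaldehyde F6. Hydride abstraction from its benzylic position with DDQ (MeNO2 or benzene, 0 °C → rt) in the presence of 17 forms 20 without water and at low temperature, where the exo/endo preference can be tuned by solvent and temperature. It comes back to the route at 21.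

Step 11. SN2 opening at the transannularly shielded C5 may be slow, and the betaine may not collapse cleanly to the strained (E)-olefin. The inversion would then be done photochemically. The fallback sets out from 13, which is irradiated (254 nm, methyl benzoate as singlet sensitiser, pentane/Et2O) in a closed loop through AgNO3-impregnated silica that retains the (E)-isomer as its silver complex. Release with aqueous NH3 comes back to the route at 17 and bypasses 14; no new compound is made (F0).

**Further compounds**

F1 | step 8 | (1S,2S)-2-(3-hydroxybutyl)-N-methoxy-N,3,3-trimethylcyclobutane-1-carboxamide | CC(O)CC[C@H]1[C@@H](C(=O)N(C)OC)CC1(C)C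
F2 | step 8 | 3-(1,3-dioxolan-2-yl)-1-[(1R,2S)-2-(3-hydroxybutyl)-3,3-dimethylcyclobutyl]propan-1-one | CC(O)CC[C@H]1[C@H](C(=O)CCC2OCCO2)CC1(C)C
F3 | step 8 | 4-[(1S,2R)-2-[4-(1,3-dioxolan-2-yl)but-1-en-2-yl]-4,4-dimethylcyclobutyl]butan-2-ol | CC(O)CC[C@H]1[C@H](C(=C)CCC2OCCO2)CC1(C)C
F4 | step 8 | 4-[(1S,2R)-2-[4-(1,3-dioxolan-2-yl)but-1-en-2-yl]-4,4-dimethylcyclobutyl]butan-2-one | CC(=O)CC[C@H]1[C@H](C(=C)CCC2OCCO2)CC1(C)C
F5 | step 8 | 4-[(1R,2S)-3,3-dimethyl-2-(3-oxobutyl)cyclobutyl]pent-4-enal | CC(=O)CC[C@H]1[C@H](C(=C)CCC=O)CC1(C)C
F6 | step 12 | 5-benzyl-2,4,6-trihydroxybenzene-1,3-dicarbaldehyde | O=Cc1c(O)c(C=O)c(O)c(Cc2ccccc2)c1O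
F0 | step 11 | none | none
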